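**Retrosynthetic overview**

1. Ring A is numbered C1 (carbonyl), C2, C3 (methyl-bearing alkene carbon), C4 (quaternary), C5 (CHMe), C6 (CH2). Cyclolinteinone 21 ⇒ silyl enol ether aldehyde 17 (Saegusa–Ito oxidation; C4 formyl → methyl), i.e. ring A with C1–C2 as a silyl enol ether and the C4 methyl at the aldehyde oxidation level.
2. 17 ⇒ enantioselective, asynchronous [4+2] union that closes ring A by the C3–C4 bond at the quaternary carbon (C5–C6 forms in the same event): 2-silyloxydiene 16 (C6=C1–C2=C3) + (E)-α-alkyl enal 13 (C4=C5), which already carries the complete C20 chain and the butenolide (ring B).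
3. Enabling feature: in ring A the C1 carbonyl with the C2=C3 alkene is a latent 2-silyloxy-1,3-diene, and the vicinal C4 (quaternary)/C5 (methine) pair, with the chain cis to the C5 methyl, is the imprint of an (E)-trisubstituted enal whose formyl carbon is the C4 methyl.
4. 13 ⇒ B-alkyl Suzuki–Miyaura coupling of terminal diene 8 with (Z)-2-bromobut-2-enal 11; 8 ⇒ (E)-geranylacetone 1 by terminal allylic oxidation, methylenation and butenolide annulation of the methyl ketone.
5. Ring order: butenolide ring B first (step 5), cyclohexene ring A second (step 9).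

Key step: step 9

Assumption: the protonated (S)-oxazaborolidine is taken to shield the C4-Si/C5-Re face of the coordinated s-trans enal, as for other α-substituted enals, so that the diene adds to the C4-Re/C5-Si face; if the facial sense is the opposite for 13, the (R)-catalyst is used. C3 of 17–20 is an epimer mixture that is erased in step 12.

**Route**

Step 1
Reactants: 1 (E)-geranylacetone
Product: 2 (5E,9E)-11-hydroxy-6,10-dimethylundeca-5,9-dien-2-one
Conditions: SeO2 (0.3 equiv), t-BuOOH (3 equiv), salicylic acid (0.1 equiv), CH2Cl2, rt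
Reagents that add atoms: tert-butyl hydroperoxide CC(C)(C)OO (stoichiometric oxygen source); SeO2 O=[Se]=O (catalytic oxygen carrier)
Why: SeO2 allylic oxidation (ene reaction, then [2,3]-sigmatropic shift) attacks the (E)-methyl group of the terminal isopropylidene unit of polyprenyl chains in preference to the internal alkene, so the (E)-allylic alcohol should form with the chain geometry intact.

Step 2
Reactants: 2 (5E,9E)-11-hydroxy-6,10-dimethylundeca-5,9-dien-2-one
Product: 3 (2E,6E)-2,6-dimethyl-10-oxoundeca-2,6-dienal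
Conditions: MnO2 (activated, excess), CH2Cl2, rt
Reagents that add atoms: none
Why: MnO2 oxidises allylic alcohols selectively, so the (E)-enal should form without touching the ketone or the other alkene, and any enal already formed in step 1 converges here.

Step 3
Reactants: 3 (2E,6E)-2,6-dimethyl-10-oxoundeca-2,6-dienal
Product: 4 (5E,9E)-6,10-dimethyldodeca-5,9,11-trien-2-one
Conditions: Ph3PCH3Br, KN(SiMe3)2, THF, 0 °C; then 3, −78 → 0 °C
Reagents that add atoms: methyltriphenylphosphonium bromide C[P+](c1ccccc1)(c1ccccc1)c1ccccc1.[Br-]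
Why: Wittig methylenation with the non-stabilised ylide is faster at the aldehyde than at the methyl ketone at low temperature, which should give the terminal 1,3-diene with both (E)-alkenes untouched.

Step 4
Reactants: 4 (5E,9E)-6,10-dimethyldodeca-5,9,11-trien-2-one
Product: 6 (5E,9E)-1-hydroxy-6,10-dimethyldodeca-5,9,11-trien-2-one, via potassium enolate 5 (not isolated)
Conditions: KN(SiMe3)2, THF, −78 °C; 2-(phenylsulfonyl)-3-phenyloxaziridine, −78 °C; aq. NH4Cl
Reagents that add atoms: 2-(phenylsulfonyl)-3-phenyloxaziridine O=S(=O)(N1OC1c1ccccc1)c1ccccc1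
Why: Kinetic deprotonation of the methyl ketone at the methyl group and oxygen transfer from the N-sulfonyloxaziridine to the enolate (Davis oxidation) should install the primary α-hydroxyl that becomes the lactone oxygen.

Step 5
Reactants: 6 (5E,9E)-1-hydroxy-6,10-dimethyldodeca-5,9,11-trien-2-one
Product: 8 4-[(3E,7E)-4,8-dimethyldeca-3,7,9-trien-1-yl]furan-2(5H)-one, via acyl ylide ester 7 (not isolated)
Conditions: Ph3P=C=C=O, toluene, 110 °C
Reagents that add atoms: (triphenylphosphoranylidene)ketene O=C=C=P(c1ccccc1)(c1ccccc1)c1ccccc1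
Why: O–H addition of the α-ketol to the ketenylidene ylide gives a stabilised acyl ylide, whose intramolecular Wittig reaction with the ketone closes the 4-substituted furan-2(5H)-one (ring B).

Step 6
Reactants: 9 (2E)-but-2-enal
Product: 11 (2Z)-2-bromobut-2-enal, via 2,3-dibromobutanal 10 (not isolated)
Conditions: Br2, CH2Cl2, 0 °C; then Et3N, 0 °C → rt
Reagents that add atoms: bromine BrBr
Why: Bromine addition to the enal followed by base-induced loss of HBr from the α-position (bromination–dehydrobromination) should give the α-bromo enal as the favoured (Z)-isomer, with CHO trans to CH3.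

Step 7
Reactants: 8 4-[(3E,7E)-4,8-dimethyldeca-3,7,9-trien-1-yl]furan-2(5H)-one; 11 (2Z)-2-bromobut-2-enal
Product: 13 (2E)-2-[(3E,7E)-3,7-dimethyl-10-(5-oxo-2,5-dihydrofuran-3-yl)deca-3,7-dien-1-yl]but-2-enal, via B-alkyl borane 12 (not isolated)
Conditions: 9-BBN-H, THF, 0 °C → rt; then 11, PdCl2(dppf) (5 mol%; dppf = 1,1'-bis(diphenylphosphino)ferrocene), AsPh3 (5 mol%), Cs2CO3, DMF/THF/H2O, rt
Reagents that add atoms: none
Why: 9-BBN hydroborates only the monosubstituted terminal alkene of the diene with boron at the terminal carbon, and the B-alkyl Suzuki–Miyaura coupling retains the bromoalkene geometry, so the chain ends up cis to the β-methyl and the formyl group trans to it.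

Step 8
Reactants: 14 (3E)-pent-3-en-2-one
Product: 16 triisopropyl{[(3E)-penta-1,3-dien-2-yl]oxy}silane, via lithium dienolate 15 (not isolated)
Conditions: LiN(iPr)2, THF, −78 °C; i-Pr3SiOTf, −78 → 0 °C
Reagents that add atoms: triisopropylsilyl trifluoromethanesulfonate CC(C)[Si](C(C)C)(C(C)C)OS(=O)(=O)C(F)(F)F
Why: Kinetic α′-deprotonation of the enone gives the cross-conjugated dienolate, and O-silylation should deliver the 2-silyloxy-1,3-diene with the (E)-propenyl unit retained.

Step 9
Reactants: 13 (2E)-2-[(3E,7E)-3,7-dimethyl-10-(5-oxo-2,5-dihydrofuran-3-yl)deca-3,7-dien-1-yl]but-2-enal; 16 triisopropyl{[(3E)-penta-1,3-dien-2-yl]oxy}silane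
Product: 17 (1S,6R)-1-[(3E,7E)-3,7-dimethyl-10-(5-oxo-2,5-dihydrofuran-3-yl)deca-3,7-dien-1-yl]-2,6-dimethyl-4-[(triisopropylsilyl)oxy]cyclohex-3-ene-1-carbaldehyde (C2 epimers)
Conditions: (3aS)-1-(2-methylphenyl)-3,3-diphenyltetrahydro-1H,3H-pyrrolo[1,2-c][1,3,2]oxazaborole (20 mol%), HN(SO2CF3)2 (17 mol%), 16 (3 equiv), CH2Cl2, −78 → −40 °C
Reagents that add atoms: none
Why: The protonated oxazaborolidine binds the formyl group of the s-trans enal 13, and the electron-rich diene 16 adds in a Lewis-acid-catalysed, strongly asynchronous [4+2] cycloaddition in which the C6–C5 bond (silyl enol ether carbon to enal β-carbon) leads and ring A is closed by the C3–C4 bond at the quaternary carbon. The closest known reaction type is the cationic oxazaborolidine-catalysed Diels–Alder reaction of α-substituted α,β-enals such as tiglic aldehyde or 2-methylacrolein with 2-(triisopropylsilyloxy)buta-1,3-dienes. The six-membered ring is closed in the [4+2] mode, suprafacial on both partners. C4 and C5 are set relative to each other by the (E)-geometry of the dienophile (chain cis to the C5 methyl, formyl trans) and in the absolute sense by the catalyst, which leaves the C4-Re/C5-Si face open; C3 (endo/exo) forms as a mixture and is erased in step 12. The step needs "para/ortho" regioselectivity, which the C1 silyloxy group and the methyl-substituted C3 terminus both enforce, and chemoselectivity for the enal over the butenolide and the chain alkenes, which rests on preferential formyl coordination and the low dienophilicity of the β,β-disubstituted lactone.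

Step 10
Reactants: 17 (1S,6R)-1-[(3E,7E)-3,7-dimethyl-10-(5-oxo-2,5-dihydrofuran-3-yl)deca-3,7-dien-1-yl]-2,6-dimethyl-4-[(triisopropylsilyl)oxy]cyclohex-3-ene-1-carbaldehyde (C2 epimers)
Product: 18 N-tosylhydrazone of aldehyde 17
Conditions: TsNHNH2, THF, 4 Å molecular sieves, rt → 40 °C
Reagents that add atoms: 4-methylbenzenesulfonohydrazide Cc1ccc(cc1)S(=O)(=O)NN
Why: Condensation of the aldehyde with the sulfonyl hydrazide should give the tosylhydrazone, while the C1 carbonyl stays masked as the silyl enol ether and the lactone does not condense.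

Step 11
Reactants: 18 N-tosylhydrazone of aldehyde 17
Product: 20 triisopropyl{[(4R,5R)-4-[(3E,7E)-3,7-dimethyl-10-(5-oxo-2,5-dihydrofuran-3-yl)deca-3,7-dien-1-yl]-3,4,5-trimethylcyclohex-1-en-1-yl]oxy}silane (C3 epimers), via alkyldiazene 19 (not isolated)
Conditions: catecholborane, CHCl3, 0 °C → rt; then NaOAc·3H2O, 60 °C
Reagents that add atoms: none
Why: Hydride transfer from catecholborane to the C=N bond and acetate-induced loss of sulfinate and N2 from the resulting diazene (a mild Wolff–Kishner-type reduction of tosylhydrazones) should turn the formyl carbon into the C4 methyl group without base strong enough to harm the butenolide; C4 bears no hydrogen and cannot epimerise.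

Step 12
Reactants: 20 triisopropyl{[(4R,5R)-4-[(3E,7E)-3,7-dimethyl-10-(5-oxo-2,5-dihydrofuran-3-yl)deca-3,7-dien-1-yl]-3,4,5-trimethylcyclohex-1-en-1-yl]oxy}silane (C3 epimers)
Product: 21 cyclolinteinone
Conditions: Pd(OAc)2 (1.2 equiv), MeCN/CH2Cl2, rt → 40 °C
Reagents that add atoms: none
Why: Saegusa–Ito oxidation: the regiodefined C1–C2 silyl enol ether gives a palladium enolate that loses the C3 hydrogen by β-hydride elimination, so the enone should form only toward C3 and both C3 epimers converge on the target.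

**Compound list**

1 | (5E)-6,10-dimethylundeca-5,9-dien-2-one ((E)-geranylacetone) | CC(C)=CCC/C(C)=C/CCC(C)=O | starting material
2 | (5E,9E)-11-hydroxy-6,10-dimethylundeca-5,9-dien-2-one | OC/C(C)=C/CC/C(C)=C/CCC(C)=O | intermediate
3 | (2E,6E)-2,6-dimethyl-10-oxoundeca-2,6-dienal | O=C/C(C)=C/CC/C(C)=C/CCC(C)=O | intermediate
4 | (5E,9E)-6,10-dimethyldodeca-5,9,11-trien-2-one | C=C/C(C)=C/CC/C(C)=C/CCC(C)=O | intermediate
5 | potassium (5E,9E)-6,10-dimethyldodeca-1,5,9,11-tetraen-2-olate | C=C/C(C)=C/CC/C(C)=C/CCC(=C)[O-].[K+] | intermediate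
6 | (5E,9E)-1-hydroxy-6,10-dimethyldodeca-5,9,11-trien-2-one | C=C/C(C)=C/CC/C(C)=C/CCC(=O)CO | intermediate
7 | (5E,9E)-6,10-dimethyl-2-oxododeca-5,9,11-trien-1-yl (triphenylphosphoranylidene)acetate | C=C/C(C)=C/CC/C(C)=C/CCC(=O)COC(=O)C=P(c1ccccc1)(c1ccccc1)c1ccccc1 | intermediate
8 | 4-[(3E,7E)-4,8-dimethyldeca-3,7,9-trien-1-yl]furan-2(5H)-one | C=C/C(C)=C/CC/C(C)=C/CCC1=CC(=O)OC1 | intermediate
9 | (2E)-but-2-enal (crotonaldehyde) | C/C=C/C=O | starting material
10 | 2,3-dibromobutanal | CC(Br)C(Br)C=O | intermediate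
11 | (2Z)-2-bromobut-2-enal | C/C=C(\Br)C=O | intermediate
12 | 9-[(3E,7E)-3,7-dimethyl-10-(5-oxo-2,5-dihydrofuran-3-yl)deca-3,7-dien-1-yl]-9-borabicyclo[3.3.1]nonane | B1(CC/C(C)=C/CC/C(C)=C/CCC3=CC(=O)OC3)C2CCCC1CCC2 | intermediate
13 | (2E)-2-[(3E,7E)-3,7-dimethyl-10-(5-oxo-2,5-dihydrofuran-3-yl)deca-3,7-dien-1-yl]but-2-enal | C/C=C(\CC/C(C)=C/CC/C(C)=C/CCC1=CC(=O)OC1)C=O | intermediate
14 | (3E)-pent-3-en-2-one | C/C=C/C(C)=O | starting material
15 | lithium (3E)-penta-1,3-dien-2-olate | C=C([O-])/C=C/C.[Li+] | intermediate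
16 | triisopropyl{[(3E)-penta-1,3-dien-2-yl]oxy}silane | C=C(O[Si](C(C)C)(C(C)C)C(C)C)/C=C/C | intermediate
17 | (1S,6R)-1-[(3E,7E)-3,7-dimethyl-10-(5-oxo-2,5-dihydrofuran-3-yl)deca-3,7-dien-1-yl]-2,6-dimethyl-4-[(triisopropylsilyl)oxy]cyclohex-3-ene-1-carbaldehyde (C2 epimers) | CC1C=C(O[Si](C(C)C)(C(C)C)C(C)C)C[C@@H](C)[C@@]1(C=O)CC/C(C)=C/CC/C(C)=C/CCC1=CC(=O)OC1 | intermediate
18 | N'-[(E)-{(1S,6R)-1-[(3E,7E)-3,7-dimethyl-10-(5-oxo-2,5-dihydrofuran-3-yl)deca-3,7-dien-1-yl]-2,6-dimethyl-4-[(triisopropylsilyl)oxy]cyclohex-3-en-1-yl}methylidene]-4-methylbenzenesulfonohydrazide (C2 epimers) | CC1C=C(O[Si](C(C)C)(C(C)C)C(C)C)C[C@@H](C)[C@@]1(/C=N/NS(=O)(=O)c1ccc(C)cc1)CC/C(C)=C/CC/C(C)=C/CCC1=CC(=O)OC1 | intermediate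
19 | {(1S,6R)-1-[(3E,7E)-3,7-dimethyl-10-(5-oxo-2,5-dihydrofuran-3-yl)deca-3,7-dien-1-yl]-2,6-dimethyl-4-[(triisopropylsilyl)oxy]cyclohex-3-en-1-yl}methyldiazene (C2 epimers) | CC1C=C(O[Si](C(C)C)(C(C)C)C(C)C)C[C@@H](C)[C@@]1(CN=N)CC/C(C)=C/CC/C(C)=C/CCC1=CC(=O)OC1 | intermediate
20 | triisopropyl{[(4R,5R)-4-[(3E,7E)-3,7-dimethyl-10-(5-oxo-2,5-dihydrofuran-3-yl)deca-3,7-dien-1-yl]-3,4,5-trimethylcyclohex-1-en-1-yl]oxy}silane (C3 epimers) | CC1C=C(O[Si](C(C)C)(C(C)C)C(C)C)C[C@@H](C)[C@@]1(C)CC/C(C)=C/CC/C(C)=C/CCC1=CC(=O)OC1 | intermediate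
21 | cyclolinteinone, (4R,5R)-4-[(3E,7E)-3,7-dimethyl-10-(5-oxo-2,5-dihydrofuran-3-yl)deca-3,7-dien-1-yl]-3,4,5-trimethylcyclohex-2-en-1-one | CC1=CC(=O)C[C@@H](C)[C@@]1(C)CC/C(C)=C/CC/C(C)=C/CCC1=CC(=O)OC1 | target

**Step count and risks**

Total step count: 12. Longest linear sequence: 10 steps (steps 1–5, 7, 9–12).

Steps most likely to fail:

1. Step 9 (key cycloaddition). The hindered trisubstituted enal may react slowly; facial selectivity may erode; the silyl enol ether may add 1,2 to the formyl group; the acid may trigger cation–olefin cyclisation of the polyene chain. The fallback is auxiliary-controlled and free of Lewis acid, and introduces the C3 methyl later. It sets out from 13. Thermal cycloaddition with the chiral amino siloxy diene (2R,5R)-1-[(1E)-3-(tert-butyldimethylsilyloxy)buta-1,3-dien-1-yl]-2,5-diphenylpyrrolidine (toluene, −20 °C → rt; auxiliary antipode chosen to open the same enal face) should give the amino silyl enol ether cycloadduct F1. Aqueous HF in MeCN should hydrolyse the enol ether and eliminate the amine to give the 4-formylcyclohex-2-enone F2. Conjugate addition of Me2CuLi (Et2O, −78 °C) at C3, which should outpace attack on the hindered formyl group, followed by trapping of the enolate with i-Pr3SiOTf, comes back to the route at 17.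

2. Step 7 (hydroboration/B-alkyl Suzuki–Miyaura coupling). The α-bromo enal may decompose under the basic aqueous conditions, and the alkylborane may suffer protodeboronation or β-hydride elimination after transmetalation. The fallback couples at the alcohol oxidation level and oxidises afterwards. It sets out from 11 and 8. Reduction of 11 (NaBH4, CeCl3·7H2O, MeOH, 0 °C) should give (2Z)-2-bromobut-2-en-1-ol F3. Borane 12, made from 8 as in step 7, is coupled with F3 under the same palladium catalysis to give the allylic alcohol F4. MnO2 (CH2Cl2, rt) should oxidise F4 and come back to the route at 13.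

3. Step 12 (Saegusa–Ito oxidation). Silicon-to-palladium transfer from the hindered triisopropylsilyl enol ether may be sluggish, and allylic palladation of the chain alkenes may compete. The fallback is a selenoxide elimination. It sets out from 20. PhSeCl (CH2Cl2, −78 °C) should attack the enol ether selectively and give the α-phenylselanyl ketone F5. H2O2/pyridine (CH2Cl2, 0 °C) should then effect selenoxide syn-elimination toward C3 and come back to the route at 21.

**Further compounds**

F1 | step 9 | (1S,6R)-4-(tert-butyldimethylsilyloxy)-1-[(3E,7E)-3,7-dimethyl-10-(5-oxo-2,5-dihydrofuran-3-yl)deca-3,7-dien-1-yl]-2-[(2R,5R)-2,5-diphenylpyrrolidin-1-yl]-6-methylcyclohex-3-ene-1-carbaldehyde (C2 epimers) | C1(N2[C@@H](c3ccccc3)CC[C@@H]2c2ccccc2)C=C(O[Si](C)(C)C(C)(C)C)C[C@@H](C)[C@@]1(C=O)CC/C(C)=C/CC/C(C)=C/CCC1=CC(=O)OC1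
F2 | step 9 | (1S,6R)-1-[(3E,7E)-3,7-dimethyl-10-(5-oxo-2,5-dihydrofuran-3-yl)deca-3,7-dien-1-yl]-6-methyl-4-oxocyclohex-2-ene-1-carbaldehyde | C1=CC(=O)C[C@@H](C)[C@@]1(C=O)CC/C(C)=C/CC/C(C)=C/CCC1=CC(=O)OC1
F3 | step 7 | (2Z)-2-bromobut-2-en-1-ol | C/C=C(\Br)CO
F4 | step 7 | (2E)-2-[(3E,7E)-3,7-dimethyl-10-(5-oxo-2,5-dihydrofuran-3-yl)deca-3,7-dien-1-yl]but-2-en-1-ol | C/C=C(\CC/C(C)=C/CC/C(C)=C/CCC1=CC(=O)OC1)CO
F5 | step 12 | (4R,5R)-4-[(3E,7E)-3,7-dimethyl-10-(5-oxo-2,5-dihydrofuran-3-yl)deca-3,7-dien-1-yl]-3,4,5-trimethyl-2-(phenylselanyl)cyclohexan-1-one (C2 and C3 epimers) | CC1C([Se]c2ccccc2)C(=O)C[C@@H](C)[C@@]1(C)CC/C(C)=C/CC/C(C)=C/CCC1=CC(=O)OC1
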